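The 1.4 % of starting material left in the maple run at 0.333 h is the earliest reading of the two runs, so a quick number for the fast start can rest on it and the hunch of a very quick start can be tested against it. In autocatalysis, where target turns starting material into more target, the ratio c(target)/c(starting material) grows exponentially as long as the sum of the two stays constant, so the reckoning here counts doublings. Taken as read, the leftover puts maple 14.7 doublings past its seed at that reading. That makes about 1.36 min per doubling: this is the doubling time of the ratio. It is an estimate that carries the scatter of that reading, and a leftover of 1.4 % with a scatter of 1 percentage point may be close to nothing, which would make the doubling shorter.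

all flasks: starting material 40 mM
- maple: target 0.10 mM; run made earlier
- cedar: target 0.40 mM; run made earlier
- flask: target 0.200 mM; time 2.0 h

| run | time / h | target / % | starting material / % |
|---|---|---|---|
| maple | 0.333 | 93.6 | 1.4 |
| maple | 0.833 | 84.3 | 0.5 |
| maple | 1.50 | 73.1 | 0 |
| maple | 2.50 | 58.8 | 0.6 |
| cedar | 0.667 | 88.6 | 0 |
| cedar | 1.33 | 78.1 | 0 |
| cedar | 2.00 | 67.2 | 0 |
| cedar | 2.50 | 59.7 | 0.7 |

(scatter of a reading: 1 percentage point)

- percentages count the starting material that a species holds: one side product counts as two
- steps thought possible: starting material + target -> 2 target; starting material -> target; starting material + target -> side product; target <-> isomer of the product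

- amount of target in percent of the starting material charged, at 6.0 min, 30 min and 2.0 h

The flask needs 7.64 doublings to bring the ratio to one, which on that estimate takes about 10.4 min. The same estimate allows 4.41 doublings by 6.0 min, and this reckoning therefore commits to about 9.70 % target there as a low estimate, with the doubling perhaps shorter and the amount then higher. No run was sampled earlier than 0.333 h, so starting material at 6.0 min is the reading to watch. The forecast gives 12 %, 91 % and 66 %, its first point standing somewhat above that estimate, and it warns: “This is very sensitive to the rate, and the risk lies upward.”

The flask gives 98.5 %, 90.7 % and 66.6 %.

    starting material + target → 2 target (k = 16.7 M⁻¹ s⁻¹)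
    starting material → target (k = 1.32 × 10⁻⁵ s⁻¹)
    starting material + target → side product (k = 6.08 × 10⁻⁴ M⁻¹ s⁻¹)
    target ⇌ isomer of the product (K = 210, k = 5.72 × 10⁻⁵ s⁻¹)

With 16.7 M⁻¹ s⁻¹, the doubling time of the ratio in the flask is 1.03 s, so its 7.64 doublings take 7.87 s, and the 8.64 doublings of the maple run take 8.95 s. Against that, the forward half-life of target going to the isomer of the product is 3.4 h, far longer, and the flask at 2.00 h holds 66.6 % target and 33.9 % isomer of the product.

The readings were generated by integration for substances that don't exist, and the scatter is random.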